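The readings stem from a simulated flask with constants of no real substance, and the scatter is random.

At early times I can't tell the earlier runs apart: Friday's run at 1.9 equiv of free base and Thursday's at 2.7 equiv both start the same way, with 95.9% and 94.9% of the electrophile left at 0.667 h. At 4.00 h, Sunday's, Friday's and Thursday's runs stand at 72.6%, 73.6% and 72.4%, a spread below the 5 percentage points that counts as a change.

the same everywhere: electrophile 0.11 M; gas 7.1 mM (held)

| charge | free base | remark | time |
|---|---|---|---|
| Sunday's | 1.3 equiv | run made earlier |  |
| Friday's | 1.9 equiv | run made earlier |  |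
| Thursday's | 2.7 equiv | run made earlier |  |
| west | 1.50 equiv |  | 5.0 h |
| north-east | 2.00 equiv |  | 5.0 h |
| north | 2.50 equiv |  | 5.0 h |

| run | time / h | electrophile / % | target / % |
|---|---|---|---|
| Sunday's | 0.333 | 98.6 | 0.9 |
| Sunday's | 0.833 | 93.9 | 5.1 |
| Sunday's | 1.50 | 89.4 | 8.2 |
| Sunday's | 2.50 | 83.4 | 15.7 |
| Sunday's | 4.00 | 72.6 | 23.7 |
| Friday's | 0.667 | 95.9 | 2.1 |
| Friday's | 1.33 | 92.2 | 8.6 |
| Friday's | 2.00 | 86.6 | 13.3 |
| Friday's | 3.00 | 79.2 | 19.5 |
| Friday's | 4.00 | 73.6 | 25.4 |
| Thursday's | 0.667 | 94.9 | 4.3 |
| Thursday's | 1.33 | 90.3 | 8.4 |
| Thursday's | 2.00 | 87.5 | 11.2 |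
| Thursday's | 3.00 | 78.7 | 19.7 |
| Thursday's | 4.00 | 72.4 | 25.1 |

(standard deviation of a reading: 1 percentage point)

- the numbers in the tables scatter by 1 percentage point (one standard deviation)
- at the start none of the gas is in solution

- part of the electrophile that has reacted at the end, west
- part of the electrophile that has reacted at the end, north-east
- part of the electrophile that has reacted at the end, north
- what raising the equivalents of free base from its lowest to its highest value here does to the part of the electrophile that has reacted (changes below 5 percentage points count as none) (it rises / no change / it falls)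

You asked for a quick number, so here is mine. West, north-east and north lie inside the span of free base already tried, so I treat them as one flask. I work with the fraction f of electrophile left, not the fraction made. If the electrophile is lost in proportion to what remains, ln f falls in a straight line with time t, and the slope is the thing to carry: the pseudo-first-order constant k.

f at 4.00 h, pooled = 72.9%

k = −ln f / t = 0.0791 h⁻¹

f at 5.0 h = exp(−k t) = 67.3%, so 32.7% has reacted

Your forecast is 33.5%, 33.5% and 33.5%, with no change across the base, on the ground that “no base effect should appear”. My figure lies 0.82 points below it, against a scatter of 1 point on one reading, and I agree on the trend.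

The flask gives 33.0%, 33.0% and 33.0% for west, north-east and north, a change of 0 points: no change.

    electrophile + nucleophile → acid set free + target (k = 15.0 M⁻¹ h⁻¹)
    gas ⇌ nucleophile, rate k2*(csat - [nucleophile]) (kL = 7.00 h⁻¹)
    electrophile + target → side product (k = 0.310 M⁻¹ h⁻¹)
    nucleophile + acid set free ⇌ protonated nucleophile, settled at all times (K = 9.40 × 10⁵ M⁻¹)
    acid set free + free base ⇌ salt of the base (K = 48000 M⁻¹, k = 7.90 M⁻¹ h⁻¹)

In north-east, 67% of the electrophile is left at 5.00 h, where k gave 67.3%. Now I carry k to north-east read at 12 h, where exp(−k t) gives 38.7% left. That flask has 33% of the electrophile left, with 53.4% target and 13.6% side product.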